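Compound numbers 1–14 are those of the steps and the compound list; 14 is the target.

## The problem

The target 14 is an indane with three contiguous, all-trans ring stereocentres, C1 (R), C2 (S) and C3 (R), and a fourth, exocyclic one, the (S)-carbinol carbon Cα on C1; it also carries six phenols. The ring centres can control one another, because the all-trans array is the stable one and C3 forms trans to C2 in any ring closure. Cα is different: it is an acyclic centre next to C1, whose two large substituents (the arene carbon C7a and the branched C2) are too alike for reliable 1,2-induction on a C1 ketone or aldehyde. The molecule offers no carbonyl or other handle for absolute control. The carbinol is para-hydroxybenzylic, so acids ionize it to a para-quinone methide that eliminates toward C1 or epimerizes; BBr3 demethylation or benzyl hydrogenolysis cannot follow its installation. The feature that opens a way is hidden symmetry. If the bond C3–C3a is cut and C3 is joined to the carbinol oxygen, the atoms O–Cα–C1–C2–C3 form an oxolane with identical 4-hydroxyphenyl groups on Cα and C3 and identical 3,5-dihydroxyphenyl groups on C1 and C2. With the configuration of 14 at Cα, C1 and C2 this oxolane is the meso compound 12, an isomer of 14. C3 carries a para-hydroxyphenyl group (a latent quinone methide) and C3a lies ortho and para to the hydroxyls on C4 and C6, so C3–C3a is a natural Friedel–Crafts bond; the two benzylic C–O bonds of 12 are enantiotopic, and choosing one of them fixes all four stereocentres at once.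

## Retrosynthesis

**14 to 12 (via 13).** The bond C3–C3a is cut and, in the reverse sense, C3 is joined to the carbinol oxygen. This gives meso-oxolane 12, which would open at one benzylic C–O bond to para-quinone methide 13 and close onto the resorcinol ring.
- Against the neighbouring cut at C1–C2, this cut keeps that bond and its two stereocentres intact and makes the last step an isomerization with no reagent and no protecting group.
- The precursor 12 is achiral and symmetric.
- In 12 each 4-hydroxyphenyl group is trans to the resorcinol ring on the next carbon. Traced through the opening, this is the (αS,1R) relation of 14, and the cis relation of the two resorcinol rings becomes trans-1,2 on the indane.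
- The forward step must cleave the C–O bond at the (R)-configured benzylic carbon and leave the (S)-configured one as the carbinol, and C–C closure must outrun re-ionization of the product.

**12 to 11.** The six phenols are masked as triisopropylsilyl ethers. This is the one group that survives enolate chemistry, borohydride and catalytic acid, leaves under buffered fluoride without touching the benzylic ether, and shields the carbon ortho to oxygen so that 11 cannot undergo the Friedel–Crafts closure too early.

**11 to 10 to 9.** The two C–O bonds of the oxolane are cut, giving diol 10. Closure under reversible, acid-catalysed conditions places each 2- and 5-aryl group trans to its neighbour whatever the carbinol configuration of 10. Therefore 10 can come from an unselective reduction of meso-diketone 9, and only the meso relation of C2 and C3 has to be secured beforehand.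

**9 to 5 (via 6, 7, 8).** The central C2–C3 bond is cut, halving the molecule to deoxybenzoin 5. The forward reaction is the oxidative dimerization of enolate 6 through alpha-iodo ketone 7. Both new centres are alpha to a ketone, so the dl isomer 8 and meso 9 equilibrate with base, and the meso isomer (both aryl/aryl and aroyl/aroyl pairs can be antiperiplanar) is drawn off.

**5 to 2 and 4, then to 1 and 3.** The aryl–CH2 bond is cut: alpha-arylation of silylated acetophenone 2 with aryl bromide 4. These come by silylation of 4′-hydroxyacetophenone 1 and 5-bromoresorcinol 3, both commercial.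

## Roads not taken

**Alternative 1:** The most obvious, biomimetic cut is at C1–C2 together with C3–C3a. Forward, one-electron oxidation of resveratrol A1 would couple two radicals to the bis(para-quinone methide) A2; one half closes by Friedel–Crafts reaction and the other adds water. The chosen plan is better for three reasons:
- The radical coupling competes with other coupling modes and gives A2 as a meso/dl mixture.
- Nothing controls the absolute configuration.
- Water adds to the second quinone methide without facial control, in competition with elimination toward C1.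

The chosen plan makes the same bond at the ketone level, where meso and dl equilibrate, and stores both benzylic oxidation levels in a stable ether so that a catalyst decides which one reacts.

**Alternative 2:** Cut C3–C3a and the exocyclic C1–Cα bond. Forward, a Nazarov cyclization of aryl vinyl ketone A3 gives trans-2,3-diarylindanone A4, followed by one-carbon homologation at C1 and addition of an aryl nucleophile. The chosen plan is better because:
- The Nazarov step gives a racemate; no close asymmetric precedent exists for this substrate class.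
- The C1 carbonyl, between a peri hydrogen and the C2 aryl, is hindered toward olefination.
- Cα is set last by 1,2-induction from C1, whose sense is not predictable.
- The methyl ethers needed for the acid step cannot be removed once the carbinol exists.
- The route is several steps longer.

**Alternative 3:** Keep the symmetric dimer but break the symmetry by reduction. Diketone A5 (methyl ethers in place of the silyl ethers of 9) is mono-reduced with a chiral hydrogenation catalyst under dynamic kinetic resolution to keto alcohol A6. The carbinol is ionized for Friedel–Crafts closure to aroylindane A7, C1 epimerizes to trans, and the ketone is reduced last. The chosen plan is better because: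
- The enantio-determining reduction must tell apart two large alpha substituents (aryl against a diarylethyl chain), and mono- against bis-reduction is statistical.
- A6 can divert to a cyclic enol ether under acid.
- The final reduction faces the same ambiguous 1,2-induction as in Alternative 2.
- Deprotection would follow carbinol formation.

The chosen plan sets the Cα/C1 relation thermodynamically in a ring and ends with an isomerization.

Key step: step 8

Assumption: which enantiomer of the chiral phosphoric acid cleaves the C–O bond at the (R)-configured carbon of 12 cannot be read from precedent; the acid of step 8 is defined as the one that does so.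

## Steps

Step 1
Reactants: 1 1-(4-hydroxyphenyl)ethan-1-one
Product: 2 1-{4-[(triisopropylsilyl)oxy]phenyl}ethan-1-one
Conditions: TIPSCl (1.1 equiv), imidazole (2 equiv), DMF, rt
Reagents that add atoms: chlorotriisopropylsilane (TIPSCl), CC(C)[Si](Cl)(C(C)C)C(C)C
Why: Imidazole-promoted O-silylation of a phenol; the triisopropylsilyl ether is chosen because it should survive phosphate base, amide base, borohydride and catalytic acid and leave with fluoride.

Step 2
Reactants: 3 5-bromobenzene-1,3-diol
Product: 4 1-bromo-3,5-bis[(triisopropylsilyl)oxy]benzene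
Conditions: TIPSCl (2.2 equiv), imidazole (4 equiv), DMF, rt
Reagents that add atoms: chlorotriisopropylsilane (TIPSCl), CC(C)[Si](Cl)(C(C)C)C(C)C
Why: The same O-silylation, twice; both hydroxyls are unhindered.

Step 3
Reactants: 2 1-{4-[(triisopropylsilyl)oxy]phenyl}ethan-1-one; 4 1-bromo-3,5-bis[(triisopropylsilyl)oxy]benzene
Product: 5 2-{3,5-bis[(triisopropylsilyl)oxy]phenyl}-1-{4-[(triisopropylsilyl)oxy]phenyl}ethan-1-one
Conditions: Pd2(dba)3 (1 mol%), Xantphos (2.4 mol%), K3PO4 (2.3 equiv), toluene, 80 °C; 2 in slight excess (1.2 equiv)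
Reagents that add atoms: none
Why: Palladium-catalysed alpha-arylation of a methyl ketone enolate with an aryl bromide (oxidative addition to zerovalent palladium, enolate transmetallation, reductive elimination); the wide-bite-angle bisphosphine, the weak phosphate base and excess ketone favour mono-arylation and spare the aryl silyl ethers.

Step 4
Reactants: 5 2-{3,5-bis[(triisopropylsilyl)oxy]phenyl}-1-{4-[(triisopropylsilyl)oxy]phenyl}ethan-1-one (two molecules)
Product: 9 meso-(2R,3S)-2,3-bis{3,5-bis[(triisopropylsilyl)oxy]phenyl}-1,4-bis{4-[(triisopropylsilyl)oxy]phenyl}butane-1,4-dione, via lithium enolate 6 (not isolated), via alpha-iodo ketone 7 (not isolated), via dl-diketone 8 (not isolated)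
Conditions: LiN(iPr)2 (LDA, 1.05 equiv), THF, −78 °C; I2 (0.5 equiv), −78 °C to rt; then DBU (0.3 equiv), MeCN, 50 °C, meso isomer removed by crystallization, mother liquor re-equilibrated
Reagents that add atoms: none
Why: Oxidative enolate homocoupling: half of enolate 6 is iodinated to 7, which the other half displaces; the two new stereocentres are alpha to ketones, so DBU interconverts dl 8 and meso 9, and the meso isomer, which alone can place both aryl pairs and both aroyl pairs antiperiplanar, is expected to predominate and to be the less soluble one.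

Step 5
Reactants: 9 meso-(2R,3S)-2,3-bis{3,5-bis[(triisopropylsilyl)oxy]phenyl}-1,4-bis{4-[(triisopropylsilyl)oxy]phenyl}butane-1,4-dione
Product: 10 (2R,3S)-2,3-bis{3,5-bis[(triisopropylsilyl)oxy]phenyl}-1,4-bis{4-[(triisopropylsilyl)oxy]phenyl}butane-1,4-diol (mixture of epimers at C1 and C4)
Conditions: LiBH4 (3 equiv), THF, 0 °C to rt
Reagents that add atoms: none
Why: Borohydride reduction of two aryl ketones; no facial selectivity is asked for, because both carbinol centres are reset under thermodynamic control in step 6, and C2/C3 are no longer epimerizable once the ketones are gone.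

Step 6
Reactants: 10 (2R,3S)-2,3-bis{3,5-bis[(triisopropylsilyl)oxy]phenyl}-1,4-bis{4-[(triisopropylsilyl)oxy]phenyl}butane-1,4-diol
Product: 11 meso-(2R,3S,4R,5S)-3,4-bis{3,5-bis[(triisopropylsilyl)oxy]phenyl}-2,5-bis{4-[(triisopropylsilyl)oxy]phenyl}oxolane
Conditions: TsOH·H2O (10 mol%), CH2Cl2, 0 °C to rt, until the isomer ratio no longer changes
Reagents that add atoms: none
Why: Acid-catalysed cyclodehydration (SN1 etherification through a para-silyloxybenzylic cation, 5-exo closure by the second hydroxyl); the benzylic C–O bonds of the product re-ionize under the same acid, so all carbinol epimers of 10 should converge on the isomer with each 2- and 5-aryl group trans to its neighbour, which with the fixed cis-3,4 relation is the meso compound; Friedel–Crafts closure is held back because the only carbon that could attack is flanked by a triisopropylsilyloxy group that would end up peri to the aryl on the new ring.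

Step 7
Reactants: 11 meso-(2R,3S,4R,5S)-3,4-bis{3,5-bis[(triisopropylsilyl)oxy]phenyl}-2,5-bis{4-[(triisopropylsilyl)oxy]phenyl}oxolane
Product: 12 meso-(2R,3S,4R,5S)-3,4-bis(3,5-dihydroxyphenyl)-2,5-bis(4-hydroxyphenyl)oxolane
Conditions: Bu4NF (6.6 equiv), AcOH (6.6 equiv), THF, 0 °C
Reagents that add atoms: none
Why: Fluoride cleavage of six aryl silyl ethers; the acetic acid buffer keeps the phenols protonated so that no phenoxide opens the para-hydroxybenzylic ether, and no stereocentre is touched.

Step 8
Reactants: 12 meso-(2R,3S,4R,5S)-3,4-bis(3,5-dihydroxyphenyl)-2,5-bis(4-hydroxyphenyl)oxolane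
Product: 14 (1R,2S,3R)-2-(3,5-dihydroxyphenyl)-1-[(S)-hydroxy(4-hydroxyphenyl)methyl]-3-(4-hydroxyphenyl)-2,3-dihydro-1H-indene-4,6-diol, via para-quinone methide alcohol 13 (not isolated)
Conditions: 3,3′-bis(2,4,6-triisopropylphenyl)-1,1′-binaphthyl-2,2′-diyl hydrogen phosphate (10 mol%) of the handedness required for 14, EtOAc/CH2Cl2 1:3, 0.02 M, 25 °C, stopped when 12 is consumed
Reagents that add atoms: none
Why: Proposed new method: the chiral phosphoric acid should bind the oxolane oxygen and the para-hydroxyl of one 2-aryl group, so that heterolysis of that benzylic C–O bond gives the neutral para-quinone methide 13 while the other C–O bond, and with it the (S)-carbinol centre, is never broken; the closest known reaction type is the phosphoric-acid-catalysed Friedel–Crafts 1,6-addition of electron-rich phenols to para-quinone methides generated in situ from para-hydroxybenzyl alcohols, taken together with acid-catalysed desymmetrizing openings of meso cyclic ethers. The resorcinol ring two carbons away then attacks the methide carbon through its carbon ortho to one hydroxyl and para to the other (5-exo-trig on the exocyclic C=C; the nearer resorcinol ring could only close a four-membered ring and the 4-hydroxyphenyl ring offers only a carbon meta to its hydroxyl), and rearomatization gives 14. The new stereocentre C3 is set by the substrate: the 4-hydroxyphenyl group on the methide carbon takes the side away from the aryl on C2, giving the trans-2,3 relation. C1, C2 and Cα are already present in 12, whose cis-3,4 relation becomes trans-1,2 on the indane and whose trans-2,3 relation becomes the (αS,1R) pair. The one selectivity that the catalyst must supply is between the two enantiotopic C–O bonds (cleavage at the (R)-configured carbon leads to 14, at the (S)-configured carbon to its enantiomer); since opening is reversible this is decided in the C–C bond-forming transition state, where the phosphate can bridge the quinone methide oxygen and the hydroxyl next to the attacking carbon, two anchoring points that the free phenols of 12 provide, and meets stereocentres of opposite configuration on the two sides. Reclosure through oxygen only returns 12, and the carbinol left in 14 is of the configuration that the catalyst ionizes slowly and stands trans to the C2 aryl, so no second cyclization can follow.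

## Compound list

1 | 1-(4-hydroxyphenyl)ethan-1-one | CC(=O)c1ccc(O)cc1 | starting material
2 | 1-{4-[(triisopropylsilyl)oxy]phenyl}ethan-1-one | CC(=O)c1ccc(O[Si](C(C)C)(C(C)C)C(C)C)cc1 | intermediate
3 | 5-bromobenzene-1,3-diol | Oc1cc(O)cc(Br)c1 | starting material
4 | 1-bromo-3,5-bis[(triisopropylsilyl)oxy]benzene | Brc1cc(O[Si](C(C)C)(C(C)C)C(C)C)cc(O[Si](C(C)C)(C(C)C)C(C)C)c1 | intermediate
5 | 2-{3,5-bis[(triisopropylsilyl)oxy]phenyl}-1-{4-[(triisopropylsilyl)oxy]phenyl}ethan-1-one | O=C(Cc1cc(O[Si](C(C)C)(C(C)C)C(C)C)cc(O[Si](C(C)C)(C(C)C)C(C)C)c1)c1ccc(O[Si](C(C)C)(C(C)C)C(C)C)cc1 | intermediate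
6 | lithium (Z)-enolate of 5 (not isolated) | [Li+].[O-]/C(=C\c1cc(O[Si](C(C)C)(C(C)C)C(C)C)cc(O[Si](C(C)C)(C(C)C)C(C)C)c1)c1ccc(O[Si](C(C)C)(C(C)C)C(C)C)cc1 | intermediate
7 | 2-{3,5-bis[(triisopropylsilyl)oxy]phenyl}-2-iodo-1-{4-[(triisopropylsilyl)oxy]phenyl}ethan-1-one, racemic (not isolated) | O=C(C(I)c1cc(O[Si](C(C)C)(C(C)C)C(C)C)cc(O[Si](C(C)C)(C(C)C)C(C)C)c1)c1ccc(O[Si](C(C)C)(C(C)C)C(C)C)cc1 | intermediate
8 | rac-(2R,3R)-2,3-bis{3,5-bis[(triisopropylsilyl)oxy]phenyl}-1,4-bis{4-[(triisopropylsilyl)oxy]phenyl}butane-1,4-dione, the dl isomer, one enantiomer drawn (not isolated) | O=C(c1ccc(O[Si](C(C)C)(C(C)C)C(C)C)cc1)[C@@H](c1cc(O[Si](C(C)C)(C(C)C)C(C)C)cc(O[Si](C(C)C)(C(C)C)C(C)C)c1)[C@H](c1cc(O[Si](C(C)C)(C(C)C)C(C)C)cc(O[Si](C(C)C)(C(C)C)C(C)C)c1)C(=O)c1ccc(O[Si](C(C)C)(C(C)C)C(C)C)cc1 | intermediate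
9 | meso-(2R,3S)-2,3-bis{3,5-bis[(triisopropylsilyl)oxy]phenyl}-1,4-bis{4-[(triisopropylsilyl)oxy]phenyl}butane-1,4-dione | O=C(c1ccc(O[Si](C(C)C)(C(C)C)C(C)C)cc1)[C@@H](c1cc(O[Si](C(C)C)(C(C)C)C(C)C)cc(O[Si](C(C)C)(C(C)C)C(C)C)c1)[C@@H](c1cc(O[Si](C(C)C)(C(C)C)C(C)C)cc(O[Si](C(C)C)(C(C)C)C(C)C)c1)C(=O)c1ccc(O[Si](C(C)C)(C(C)C)C(C)C)cc1 | intermediate
10 | (2R,3S)-2,3-bis{3,5-bis[(triisopropylsilyl)oxy]phenyl}-1,4-bis{4-[(triisopropylsilyl)oxy]phenyl}butane-1,4-diol, mixture of C1/C4 epimers | OC(c1ccc(O[Si](C(C)C)(C(C)C)C(C)C)cc1)[C@@H](c1cc(O[Si](C(C)C)(C(C)C)C(C)C)cc(O[Si](C(C)C)(C(C)C)C(C)C)c1)[C@@H](c1cc(O[Si](C(C)C)(C(C)C)C(C)C)cc(O[Si](C(C)C)(C(C)C)C(C)C)c1)C(O)c1ccc(O[Si](C(C)C)(C(C)C)C(C)C)cc1 | intermediate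
11 | meso-(2R,3S,4R,5S)-3,4-bis{3,5-bis[(triisopropylsilyl)oxy]phenyl}-2,5-bis{4-[(triisopropylsilyl)oxy]phenyl}oxolane | O1[C@H](c2ccc(O[Si](C(C)C)(C(C)C)C(C)C)cc2)[C@@H](c2cc(O[Si](C(C)C)(C(C)C)C(C)C)cc(O[Si](C(C)C)(C(C)C)C(C)C)c2)[C@@H](c2cc(O[Si](C(C)C)(C(C)C)C(C)C)cc(O[Si](C(C)C)(C(C)C)C(C)C)c2)[C@@H]1c1ccc(O[Si](C(C)C)(C(C)C)C(C)C)cc1 | intermediate
12 | meso-(2R,3S,4R,5S)-3,4-bis(3,5-dihydroxyphenyl)-2,5-bis(4-hydroxyphenyl)oxolane | O1[C@H](c2ccc(O)cc2)[C@@H](c2cc(O)cc(O)c2)[C@@H](c2cc(O)cc(O)c2)[C@@H]1c1ccc(O)cc1 | intermediate
13 | 4-[(2S,3R,4S)-2,3-bis(3,5-dihydroxyphenyl)-4-hydroxy-4-(4-hydroxyphenyl)butylidene]cyclohexa-2,5-dien-1-one (not isolated) | O[C@H](c1ccc(O)cc1)[C@@H](c1cc(O)cc(O)c1)[C@@H](c1cc(O)cc(O)c1)C=C1C=CC(=O)C=C1 | intermediate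
14 | (1R,2S,3R)-2-(3,5-dihydroxyphenyl)-1-[(S)-hydroxy(4-hydroxyphenyl)methyl]-3-(4-hydroxyphenyl)-2,3-dihydro-1H-indene-4,6-diol | Oc1ccc([C@@H]2c3c(O)cc(O)cc3[C@H]([C@H](O)c3ccc(O)cc3)[C@H]2c2cc(O)cc(O)c2)cc1 | target

## Step count and least certain steps

Total step count: 8. Longest linear sequence: 7 (steps 1 or 2, then 3 to 8).

**Step 8 (key step, proposed new method).**
- What may go wrong: poor discrimination between the two enantiotopic C–O bonds, because the catalyst binds far from the stereocentres that differ. The carbinol of the product may re-ionize, followed by elimination toward C1 or by epimerization. The carbinol configuration may also erode if the opened intermediate recloses to a 2,3-cis oxolane that then opens at the other end.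
- Fallback (known chemistry), from 12 back to 14: an achiral Brønsted acid (diphenyl phosphate, EtOAc/CH2Cl2, 25 °C) effects the same opening and Friedel–Crafts closure without bias. It gives 14 together with its mirror image, (1S,2R,3S)-2-(3,5-dihydroxyphenyl)-1-[(R)-hydroxy(4-hydroxyphenyl)methyl]-3-(4-hydroxyphenyl)-2,3-dihydro-1H-indene-4,6-diol F1, as the racemate. This is resolved by preparative chromatography on a chiral stationary phase (amylose tris(3,5-dimethylphenylcarbamate)).

**Step 4.**
- What may go wrong: iodination may outpace displacement at the hindered alpha carbon, leading to over-oxidation toward the unsaturated enedione. The base equilibration may also leave much dl isomer in solution if the meso isomer does not crystallize from a hexasilylated mixture.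
- Fallback, from 5 back to 9: the two roles are separated. Bromination of 5 (PhNMe3Br3, THF, 0 °C) gives 2-{3,5-bis[(triisopropylsilyl)oxy]phenyl}-2-bromo-1-{4-[(triisopropylsilyl)oxy]phenyl}ethan-1-one F2. This is added slowly at −78 °C to one equivalent of preformed enolate 6 (SN2 alkylation), and the resulting mixture of 8 and 9 is equilibrated with DBU and separated by chromatography to give 9.

**Step 6.**
- What may go wrong: premature C-alkylation of a resorcinol ring, or E1 loss from the benzylic cation to a stilbene-type alkene, before the oxolane has reached its thermodynamic configuration.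
- Fallback, from 9 back to 12: the arenes are switched off with acetates.
  - Desilylation of 9 (Bu4NF, AcOH, THF) gives meso-(2R,3S)-2,3-bis(3,5-dihydroxyphenyl)-1,4-bis(4-hydroxyphenyl)butane-1,4-dione F3.
  - Acetylation (Ac2O, pyridine) gives its hexaacetate, meso-(2R,3S)-2,3-bis(3,5-diacetoxyphenyl)-1,4-bis(4-acetoxyphenyl)butane-1,4-dione F4.
  - Reduction (BH3·THF, 0 °C) gives (2R,3S)-2,3-bis(3,5-diacetoxyphenyl)-1,4-bis(4-acetoxyphenyl)butane-1,4-diol F5.
  - Cyclodehydration with a stronger acid (TfOH, 5 mol%, CH2Cl2) can now only go through oxygen and gives meso-(2R,3S,4R,5S)-3,4-bis(3,5-diacetoxyphenyl)-2,5-bis(4-acetoxyphenyl)oxolane F6.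
  - Methanolysis (K2CO3, MeOH, 0 °C) returns the route at 12.

## Further compounds

F1 | step 8 | (1S,2R,3S)-2-(3,5-dihydroxyphenyl)-1-[(R)-hydroxy(4-hydroxyphenyl)methyl]-3-(4-hydroxyphenyl)-2,3-dihydro-1H-indene-4,6-diol (enantiomer of 14) | Oc1ccc([C@H]2c3c(O)cc(O)cc3[C@@H]([C@@H](O)c3ccc(O)cc3)[C@@H]2c2cc(O)cc(O)c2)cc1
F2 | step 4 | 2-{3,5-bis[(triisopropylsilyl)oxy]phenyl}-2-bromo-1-{4-[(triisopropylsilyl)oxy]phenyl}ethan-1-one (racemic) | O=C(C(Br)c1cc(O[Si](C(C)C)(C(C)C)C(C)C)cc(O[Si](C(C)C)(C(C)C)C(C)C)c1)c1ccc(O[Si](C(C)C)(C(C)C)C(C)C)cc1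
F3 | step 6 | meso-(2R,3S)-2,3-bis(3,5-dihydroxyphenyl)-1,4-bis(4-hydroxyphenyl)butane-1,4-dione | O=C(c1ccc(O)cc1)[C@@H](c1cc(O)cc(O)c1)[C@@H](c1cc(O)cc(O)c1)C(=O)c1ccc(O)cc1
F4 | step 6 | meso-(2R,3S)-2,3-bis(3,5-diacetoxyphenyl)-1,4-bis(4-acetoxyphenyl)butane-1,4-dione | O=C(c1ccc(OC(C)=O)cc1)[C@@H](c1cc(OC(C)=O)cc(OC(C)=O)c1)[C@@H](c1cc(OC(C)=O)cc(OC(C)=O)c1)C(=O)c1ccc(OC(C)=O)cc1
F5 | step 6 | (2R,3S)-2,3-bis(3,5-diacetoxyphenyl)-1,4-bis(4-acetoxyphenyl)butane-1,4-diol (mixture of C1/C4 epimers) | OC(c1ccc(OC(C)=O)cc1)[C@@H](c1cc(OC(C)=O)cc(OC(C)=O)c1)[C@@H](c1cc(OC(C)=O)cc(OC(C)=O)c1)C(O)c1ccc(OC(C)=O)cc1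
F6 | step 6 | meso-(2R,3S,4R,5S)-3,4-bis(3,5-diacetoxyphenyl)-2,5-bis(4-acetoxyphenyl)oxolane | O1[C@H](c2ccc(OC(C)=O)cc2)[C@@H](c2cc(OC(C)=O)cc(OC(C)=O)c2)[C@@H](c2cc(OC(C)=O)cc(OC(C)=O)c2)[C@@H]1c1ccc(OC(C)=O)cc1
A1 | alternative 1 | resveratrol, 5-[(E)-2-(4-hydroxyphenyl)ethenyl]benzene-1,3-diol | Oc1ccc(/C=C/c2cc(O)cc(O)c2)cc1
A2 | alternative 1 | meso-4,4′-[(2R,3S)-2,3-bis(3,5-dihydroxyphenyl)butane-1,4-diylidene]bis(cyclohexa-2,5-dien-1-one) | O=C1C=CC(=C[C@@H](c2cc(O)cc(O)c2)[C@@H](c2cc(O)cc(O)c2)C=C2C=CC(=O)C=C2)C=C1
A3 | alternative 2 | (E)-1,2-bis(3,5-dimethoxyphenyl)-3-(4-methoxyphenyl)prop-2-en-1-one | COc1ccc(/C=C(/C(=O)c2cc(OC)cc(OC)c2)c2cc(OC)cc(OC)c2)cc1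
A4 | alternative 2 | (2R,3R)-2-(3,5-dimethoxyphenyl)-4,6-dimethoxy-3-(4-methoxyphenyl)-2,3-dihydro-1H-inden-1-one | COc1ccc([C@@H]2c3c(OC)cc(OC)cc3C(=O)[C@H]2c2cc(OC)cc(OC)c2)cc1
A5 | alternative 3 | 2,3-bis(3,5-dimethoxyphenyl)-1,4-bis(4-methoxyphenyl)butane-1,4-dione (meso/dl mixture) | COc1ccc(cc1)C(=O)C(c1cc(OC)cc(OC)c1)C(c1cc(OC)cc(OC)c1)C(=O)c1ccc(OC)cc1
A6 | alternative 3 | (3S)-2,3-bis(3,5-dimethoxyphenyl)-4-hydroxy-1,4-bis(4-methoxyphenyl)butan-1-one (C2 and C4 not fixed) | COc1ccc(cc1)C(=O)C(c1cc(OC)cc(OC)c1)[C@@H](c1cc(OC)cc(OC)c1)C(O)c1ccc(OC)cc1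
A7 | alternative 3 | [(1R,2S,3R)-2-(3,5-dimethoxyphenyl)-4,6-dimethoxy-3-(4-methoxyphenyl)-2,3-dihydro-1H-inden-1-yl](4-methoxyphenyl)methanone | COc1ccc([C@@H]2c3c(OC)cc(OC)cc3[C@H](C(=O)c3ccc(OC)cc3)[C@H]2c2cc(OC)cc(OC)c2)cc1
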